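If a racemate meets a single-handed catalyst, the excess left in the substrate follows from how fast the two hands react and how far the faster one has gone.

| flask | left-handed substrate | right-handed substrate | solid reagent | precatalyst | remark | time |
|---|---|---|---|---|---|---|
| Saturday's | 0.10 M | 0.10 M | 0.080 M | 1 mM | run made earlier |  |
| Friday's | 0.10 M | 0.10 M | 0.080 M | 1.7 mM | run made earlier |  |
| Sunday's | 0.10 M | 0.10 M | 0.040 M | 0.75 mM | run made earlier |  |
| flask | 0.10 M | 0.10 M | 0.0800 M | 0.75 mM |  | 8.0 d |

| run | time / d | right-handed substrate / % | left-handed substrate / % | left-handed product / % |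
|---|---|---|---|---|
| Saturday's | 0.625 | 49.4 | 44.5 | 3.1 |
| Saturday's | 1.25 | 50.5 | 45.2 | 4.7 |
| Saturday's | 2.50 | 47.7 | 41.3 | 7.6 |
| Saturday's | 4.00 | 47.5 | 42.4 | 7.4 |
| Saturday's | 8.00 | 46.9 | 39.7 | 8.3 |
| Friday's | 0.625 | 49.3 | 46.2 | 6.2 |
| Friday's | 1.25 | 46.3 | 41.7 | 6.0 |
| Friday's | 2.50 | 47.1 | 42.7 | 9.7 |
| Friday's | 4.00 | 49.1 | 41.0 | 10.9 |
| Friday's | 8.00 | 45.0 | 38.1 | 10.0 |
| Sunday's | 0.625 | 50.0 | 47.2 | 1.2 |
| Sunday's | 1.25 | 48.6 | 47.1 | 3.6 |
| Sunday's | 2.50 | 50.8 | 45.6 | 5.2 |
| Sunday's | 4.00 | 46.1 | 43.5 | 5.5 |
| Sunday's | 8.00 | 47.7 | 42.8 | 4.4 |

(standard deviation of a reading: 1 percentage point)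

- free catalyst is single-handed; left-handed substrate and right-handed substrate are mirror images of each other, charged as a racemate, each of them at the stated concentration
- solid, in amounts per volume of the solution: solid reagent
- at the start none of the solid reagent is in solution

- whether the excess of right-handed substrate over left-handed substrate among what is left of the two reaches 99% by 8.0 d (no / yes)
- the highest excess of right-handed substrate over left-handed substrate among what is left of the two up to 8.0 d

1. Both substrates meet the same free catalyst, so however that catalyst fades, one ratio can be frozen: the selectivity factor 3.04, the logarithm of the left-handed rest over that of the right-handed rest, each rest a part of its own charge, pooled over the last readings of the earlier runs.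

2. This looks contradictory: left-handed substrate reacts 3.04 times as fast, yet Saturday's excess reads 8.31%.

3. The rule clears it up. The right-handed rest is the left-handed rest raised to the power one over the selectivity factor, and the excess is the difference of the two rests over their sum. Saturday's left-handed rest of 79.4% then gives 7.72%, so a modest factor on a small conversion gives a small excess.

4. This flask has Sunday's precatalyst and Saturday's solid reagent. My own bracket runs from 5.21%, with Sunday's rest, to 7.72%, which is below 99%.

5. The forecast says no, with a top of 7%, on the ground that “the reaction stalls early”.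

6. The flask gives no and a top of 6.85%. At 8.00 d, 82% of the left-handed substrate and 94% of the right-handed substrate remain. The rule with that left-handed rest gives 6.65%.

    coupling partner + free catalyst + left-handed substrate → free catalyst + left-handed product (k = 0.140 L² mol⁻² s⁻¹)
    solid reagent ⇌ coupling partner, rate k2*(cs2 - [coupling partner]) while solid is left; crystals form when [coupling partner] > cs2 (solubility = 0.0500 M, k = 5.30 × 10⁻⁵ s⁻¹)
    precatalyst → free catalyst (k = 3.10 × 10⁻⁵ s⁻¹)
    2 free catalyst → spent catalyst (k = 0.0980 L mol⁻¹ s⁻¹)
    coupling partner + free catalyst + right-handed substrate → free catalyst + right-handed product (k = 0.0430 L² mol⁻² s⁻¹)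

7. With 0.0030 M of precatalyst, the neighbour flask ends with 73% of its left-handed substrate, for which the rule gives 10.5%. The computed top there is 10.9%.

(All runs were computed with constants of no real substance; scatter was added.)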